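## Retrosynthetic overview

1. Numbering as in 1-benzofuran-2(3H)-one (O1, C2, C3, C3a, C4–C7, C7a). Sorbicillactone A ⇒ removal of the N-fumaroyl amide, the C4 sorboyl group and two acid-labile masks (tert-butyl ester, C7 enol methyl ether) leaves a Boc-protected bicyclic keto-lactone.
2. Keto-lactone ⇒ lactone C2–O1 bond (alkoxide onto methyl ester) and the C3a–C7a bond, made by 6π-electrocyclisation of a 1,4-dioxido-hexatriene ⇒ trans-3-alkenylcyclobutene-3,4-diolate (4π ring opening) ⇒ squarate-derived 4-hydroxycyclobutenone plus an (E)-alkenylmagnesium reagent from (S)-2-methylserine.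
3. Enabling feature: C7a(O)(CH3)–C7(O)=C6(CH3)–C5(=O) of the carbocycle is a ring-opened, methylated squaric acid unit, and C4–C3a is an E-vinyl pair. C3a–C7a is therefore the bond between the two ends of a hexatriene, and O-7a and C3 are cis across it, as two outward groups of a disrotatory closure must be.
4. Order of ring formation: four-membered ring (bought as dimethyl squarate, sacrificed) → six-membered carbocycle (C3a–C7a) → five-membered lactone (same flask); side chains last.

Key step: step 6

Remark on the chemistry: the enolised β-triketone/vinylogous acid of the target is one tautomeric system and is drawn throughout in the tautomer of the target SMILES.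

## Route

Step 1
Reactants: 1 (S)-2-methylserine
Product: 3 methyl (2S)-2-[(tert-butoxycarbonyl)amino]-3-hydroxy-2-methylpropanoate, via methyl ester hydrochloride 2 (not isolated)
Conditions: SOCl2, MeOH, 0 °C → reflux; evaporate; Boc2O, Et3N, THF, 50 °C
Reagents that add atoms: methanol CO; di-tert-butyl dicarbonate CC(C)(C)OC(=O)OC(=O)OC(C)(C)C
Why: Acid-catalysed (HCl from SOCl2/MeOH) Fischer esterification followed by carbamate formation with Boc2O on the hindered amine; the quaternary stereocentre has no α-hydrogen and cannot epimerise.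

Step 2
Reactants: 3 methyl (2S)-2-[(tert-butoxycarbonyl)amino]-3-hydroxy-2-methylpropanoate
Product: 4 methyl (2S)-2-[(tert-butoxycarbonyl)amino]-2-methyl-3-oxopropanoate
Conditions: Dess–Martin periodinane, CH2Cl2, 0 → 23 °C
Reagents that add atoms: none
Why: Dess–Martin oxidation of the primary alcohol stops at the aldehyde under neutral, non-aqueous conditions, and the fully substituted α-carbon rules out enolisation or epimerisation.

Step 3
Reactants: 4 methyl (2S)-2-[(tert-butoxycarbonyl)amino]-2-methyl-3-oxopropanoate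
Product: 5 methyl (2S,3E)-2-[(tert-butoxycarbonyl)amino]-4-iodo-2-methylbut-3-enoate
Conditions: CrCl2 (6 equiv), CHI3 (2 equiv), THF–1,4-dioxane, 0 → 23 °C, dark
Reagents that add atoms: iodoform IC(I)I
Why: Takai olefination, in which the geminal dichromium reagent formed from CHI3 and CrCl2 adds to the aldehyde and eliminates to the (E)-iodoalkene (E being the usual outcome of this reaction) under conditions mild enough for the α-formyl ester and the carbamate.

Step 4
Reactants: 6 dimethyl squarate
Product: 9 3-methoxy-4-methylcyclobut-3-ene-1,2-dione, via lithium alkoxide adduct 7 (not isolated), via tertiary trifluoroacetate 8 (not isolated)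
Conditions: MeLi (1.05 equiv), THF, −78 °C; (CF3CO)2O, −78 °C; H2O, −78 → 23 °C
Reagents that add atoms: methyllithium [Li]C; water O
Why: 1,2-Addition of MeLi to one squarate carbonyl and trifluoroacetylation of the resulting alkoxide trigger ionisation and hydrolysis of the transposed vinylogous ester, the standard squarate-to-3-alkoxy-4-alkylcyclobutenedione exchange that replaces OCH3 by CH3.

Step 5
Reactants: 9 3-methoxy-4-methylcyclobut-3-ene-1,2-dione
Product: 10 4-hydroxy-3-methoxy-2,4-dimethylcyclobut-2-en-1-one (racemic)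
Conditions: MeLi (1.0 equiv), THF, −78 °C; sat. aq. NH4Cl
Reagents that add atoms: methyllithium [Li]C
Why: Nucleophilic 1,2-addition of MeLi goes to the more electrophilic, ketone-like C2 carbonyl (next to the methoxy-bearing carbon) and not to the vinylogous-ester carbonyl C1, the known regiochemistry for 3-alkoxy-4-alkylcyclobutenediones; the new stereocentre is racemic and is destroyed in step 6.

Step 6
Reactants: 10 4-hydroxy-3-methoxy-2,4-dimethylcyclobut-2-en-1-one; 5 methyl (2S,3E)-2-[(tert-butoxycarbonyl)amino]-4-iodo-2-methylbut-3-enoate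
Product: 16 tert-butyl N-[(3S,3aR,7aS)-7-methoxy-3,6,7a-trimethyl-2,5-dioxo-2,3,3a,4,5,7a-hexahydro-1-benzofuran-3-yl]carbamate, via chloromagnesium alkoxide 11 (not isolated), via alkenylmagnesium 12 (not isolated), via cyclobutenediolate 13 (not isolated), via dioxidotriene 14 (not isolated), via cyclohexadienolate 15 (not isolated)
Conditions: 5, iPrMgCl·LiCl (2.1 equiv), THF, −30 → 0 °C; added to 10, iPrMgCl·LiCl (1.0 equiv), LaCl3·2LiCl (1.0 equiv), THF, −78 °C; −78 → 23 °C, then 45 °C; aq. citric acid
Reagents that add atoms: none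
Why: Proposed new method: the alkenylmagnesium 12 should add 1,2 to the vinylogous-ester carbonyl of 11, syn to the neighbouring O–Mg (delivery by the metal alkoxide), to give the trans-cyclobutene-3,4-diolate 13, whose strained sigma bond between the two oxygen-bearing ring carbons (C5–C7a in the numbering of 16) opens in a thermal conrotatory 4π process with both oxido groups turning outward and the alkenyl group and the C7a methyl turning inward, giving dioxido-hexatriene 14; thermal disrotatory 6π-electrocyclisation of 14 then forms the C3a–C7a bond, and the C7a alkoxide of 15, now cis to the ester carbon, closes the lactone with loss of methoxide. The closest known reaction types are the ring expansion of cyclobutenones to cyclohexenones by alkenyl-metal addition, oxy-anion-accelerated 4π opening and 6π closure, and the cascades that follow twofold alkenyl-anion addition to squarate esters (4π opening of a trans-cyclobutenediolate); new here are a triene terminus that is itself an enolate carbon carrying O and CH3, and the terminating lactonisation. The six-membered ring closes by 6π-disrotatory electrocyclisation and the five-membered ring by 5-exo-trig addition–elimination at the ester carbonyl. The relative configuration at C3a/C7a follows from orbital symmetry, because the two outward groups (O on C7a and the amino-acid carbon on the E-alkene terminus C3a) must end up cis, so H-3a and CH3-7a are cis and the lactone can only be cis-fused. The absolute configuration is relayed from the (S)-quaternary carbon of 12: in the boat-like transition state the bulky N-magnesiated carbamate should lie anti to the forming bond, the flat ester should take the crowded inside position over the new ring (within reach of the C7a–O–Mg, whose lactone carbonyl it becomes) and CH3 the outside position, which leads to (3aR,7aS). The step needs trans addition, outward rotation of both oxido groups and this facial selectivity; the first two are secured by the metal alkoxide and by the strong donor character of the oxido substituents, and a cis adduct can only open to a bis-enolate with the alkenyl group outward that cannot cyclise, so it costs material but gives no isomer of 16.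

Step 7
Reactants: 16 tert-butyl N-[(3S,3aR,7aS)-7-methoxy-3,6,7a-trimethyl-2,5-dioxo-2,3,3a,4,5,7a-hexahydro-1-benzofuran-3-yl]carbamate; 17 (2E,4E)-hexa-2,4-dienoyl chloride
Product: 19 tert-butyl N-[(3S,3aR,4Z,7aS)-4-[(2E,4E)-1-hydroxyhexa-2,4-dien-1-ylidene]-7-methoxy-3,6,7a-trimethyl-2,5-dioxo-2,3,3a,4,5,7a-hexahydro-1-benzofuran-3-yl]carbamate, via dilithiated enolate 18 (not isolated)
Conditions: LiN(SiMe3)2 (3.1 equiv), THF, −78 °C; 17 (1.2 equiv), −78 → −40 °C; AcOH, −78 °C
Reagents that add atoms: none
Why: Kinetic deprotonation at −78 °C, first at N–H and then at C4 (the only enolisable carbon), gives lithium enolate 18, whose Claisen-type C-acylation by the acid chloride should yield the β-diketone as its chelated enol, so C4 becomes sp2 and no stereocentre is created or touched (C3 has no hydrogen and H-3a is not acidic).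

Step 8
Reactants: 19 tert-butyl N-[(3S,3aR,4Z,7aS)-4-[(2E,4E)-1-hydroxyhexa-2,4-dien-1-ylidene]-7-methoxy-3,6,7a-trimethyl-2,5-dioxo-2,3,3a,4,5,7a-hexahydro-1-benzofuran-3-yl]carbamate
Product: 20 (3S,3aR,4Z,7aS)-4-[(2E,4E)-1-hydroxyhexa-2,4-dien-1-ylidene]-7-methoxy-3,6,7a-trimethyl-2,5-dioxo-2,3,3a,4,5,7a-hexahydro-1-benzofuran-3-aminium trifluoroacetate
Conditions: CF3CO2H–CH2Cl2 (1:4), 0 → 23 °C; evaporate from toluene
Reagents that add atoms: trifluoroacetic acid OC(=O)C(F)(F)F
Why: Acidolysis of the tert-butyl carbamate (loss of 2-methylpropene and CO2) runs under anhydrous conditions that leave the enol methyl ether, the lactone and the dienone intact, and the amine is kept as its ammonium salt so that it cannot condense with the neighbouring β-diketone.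

Step 9
Reactants: 20 (3S,3aR,4Z,7aS)-4-[(2E,4E)-1-hydroxyhexa-2,4-dien-1-ylidene]-7-methoxy-3,6,7a-trimethyl-2,5-dioxo-2,3,3a,4,5,7a-hexahydro-1-benzofuran-3-aminium trifluoroacetate; 21 (2E)-4-tert-butoxy-4-oxobut-2-enoic acid
Product: 23 tert-butyl (2E)-4-{[(3S,3aR,4Z,7aS)-4-[(2E,4E)-1-hydroxyhexa-2,4-dien-1-ylidene]-7-methoxy-3,6,7a-trimethyl-2,5-dioxo-2,3,3a,4,5,7a-hexahydro-1-benzofuran-3-yl]amino}-4-oxobut-2-enoate, via acid chloride 22 (not isolated)
Conditions: 21, 1-chloro-N,N,2-trimethylprop-1-en-1-amine, CH2Cl2, 0 °C; then 20, 2,6-lutidine, CH2Cl2, −40 → 0 °C; MeOH quench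
Reagents that add atoms: none
Why: The acid chloride 22 is made under neutral conditions that spare the tert-butyl ester and the E-alkene, and amide formation with the α-tertiary amine, set free by 2,6-lutidine only in the presence of 22, should outrun acylation of the hydrogen-bonded enols, any enol ester being cleaved by the methanol quench.

Step 10
Reactants: 23 tert-butyl (2E)-4-{[(3S,3aR,4Z,7aS)-4-[(2E,4E)-1-hydroxyhexa-2,4-dien-1-ylidene]-7-methoxy-3,6,7a-trimethyl-2,5-dioxo-2,3,3a,4,5,7a-hexahydro-1-benzofuran-3-yl]amino}-4-oxobut-2-enoate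
Product: 25 sorbicillactone A, via O-methyl acid 24 (not isolated)
Conditions: CF3CO2H–CH2Cl2 (1:2), 0 → 23 °C; evaporate; 1 M aq. HCl–THF (1:1), 40 °C
Reagents that add atoms: water O
Why: Acidolysis removes the tert-butyl ester and aqueous acid then hydrolyses the vinylogous methyl ester by conjugate addition of water at C7 and loss of methanol, conditions under which the lactone, the amide and all three stereocentres (none enolisable) should be stable.

## Compound list

1 | (S)-2-methylserine, (2S)-2-amino-3-hydroxy-2-methylpropanoic acid | C[C@](N)(CO)C(=O)O | starting material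
2 | methyl (2S)-2-amino-3-hydroxy-2-methylpropanoate hydrochloride | C[C@](N)(CO)C(=O)OC.Cl | intermediate
3 | methyl (2S)-2-[(tert-butoxycarbonyl)amino]-3-hydroxy-2-methylpropanoate | C[C@](NC(=O)OC(C)(C)C)(CO)C(=O)OC | intermediate
4 | methyl (2S)-2-[(tert-butoxycarbonyl)amino]-2-methyl-3-oxopropanoate | C[C@](NC(=O)OC(C)(C)C)(C=O)C(=O)OC | intermediate
5 | methyl (2S,3E)-2-[(tert-butoxycarbonyl)amino]-4-iodo-2-methylbut-3-enoate | C[C@](NC(=O)OC(C)(C)C)(/C=C/I)C(=O)OC | intermediate
6 | dimethyl squarate, 3,4-dimethoxycyclobut-3-ene-1,2-dione | COC1=C(OC)C(=O)C1=O | starting material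
7 | lithium 2,3-dimethoxy-1-methyl-4-oxocyclobut-2-en-1-olate (racemic) | COC1=C(OC)C(C)([O-])C1=O.[Li+] | intermediate
8 | 2,3-dimethoxy-1-methyl-4-oxocyclobut-2-en-1-yl trifluoroacetate (racemic) | COC1=C(OC)C(C)(OC(=O)C(F)(F)F)C1=O | intermediate
9 | 3-methoxy-4-methylcyclobut-3-ene-1,2-dione | COC1=C(C)C(=O)C1=O | intermediate
10 | 4-hydroxy-3-methoxy-2,4-dimethylcyclobut-2-en-1-one (racemic) | COC1=C(C)C(=O)C1(C)O | intermediate
11 | chloromagnesium alkoxide of 10 (racemic) | COC1=C(C)C(=O)C1(C)O[Mg]Cl | intermediate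
12 | N,C-dimagnesiated form of 5: methyl (2S,3E)-2-[(tert-butoxycarbonyl)(chloromagnesio)amino]-4-(chloromagnesio)-2-methylbut-3-enoate | C[C@](N([Mg]Cl)C(=O)OC(C)(C)C)(/C=C/[Mg]Cl)C(=O)OC | intermediate
13 | methyl (2S,3E)-4-[1,4-bis(chloromagnesiooxy)-3-methoxy-2,4-dimethylcyclobut-2-en-1-yl]-2-[(tert-butoxycarbonyl)(chloromagnesio)amino]-2-methylbut-3-enoate; the two O–Mg groups trans, both ring-face diastereomers (ring stereocentres left open in the SMILES) | COC1=C(C)C(O[Mg]Cl)(/C=C/[C@](C)(N([Mg]Cl)C(=O)OC(C)(C)C)C(=O)OC)C1(C)O[Mg]Cl | intermediate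
14 | methyl (2S,3E,5E,7Z)-5,8-bis(chloromagnesiooxy)-2-[(tert-butoxycarbonyl)(chloromagnesio)amino]-7-methoxy-2,6-dimethylnona-3,5,7-trienoate (both O–Mg outward, CH3-8 and the alkenyl arm inward) | C/C(O[Mg]Cl)=C(OC)\C(C)=C(O[Mg]Cl)/C=C/[C@](C)(N([Mg]Cl)C(=O)OC(C)(C)C)C(=O)OC | intermediate
15 | methyl (2S)-2-[3,6-bis(chloromagnesiooxy)-5-methoxy-4,6-dimethylcyclohexa-2,4-dien-1-yl]-2-[(tert-butoxycarbonyl)(chloromagnesio)amino]propanoate; ring C1 and C6 configured as C3a and C7a of 16 (side chain and O–Mg cis) | C1=C(O[Mg]Cl)C(C)=C(OC)[C@@](C)(O[Mg]Cl)[C@H]1[C@](C)(N([Mg]Cl)C(=O)OC(C)(C)C)C(=O)OC | intermediate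
16 | tert-butyl N-[(3S,3aR,7aS)-7-methoxy-3,6,7a-trimethyl-2,5-dioxo-2,3,3a,4,5,7a-hexahydro-1-benzofuran-3-yl]carbamate (cis-fused; NHBoc on the concave face, CH3-3 cis to H-3a and CH3-7a) | C1C(=O)C(C)=C(OC)[C@@]2(C)OC(=O)[C@@](C)(NC(=O)OC(C)(C)C)[C@@H]12 | intermediate
17 | (2E,4E)-hexa-2,4-dienoyl chloride (sorboyl chloride) | C/C=C/C=C/C(Cl)=O | starting material
18 | dilithio derivative of 16: lithium C4=C5 enolate, N-lithiated carbamate, stereocentres as in 16 | C1=C(O[Li])C(C)=C(OC)[C@@]2(C)OC(=O)[C@@](C)(N([Li])C(=O)OC(C)(C)C)[C@@H]12 | intermediate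
19 | tert-butyl N-[(3S,3aR,4Z,7aS)-4-[(2E,4E)-1-hydroxyhexa-2,4-dien-1-ylidene]-7-methoxy-3,6,7a-trimethyl-2,5-dioxo-2,3,3a,4,5,7a-hexahydro-1-benzofuran-3-yl]carbamate | C/C=C/C=C/C(O)=C1/C(=O)C(C)=C(OC)[C@@]2(C)OC(=O)[C@@](C)(NC(=O)OC(C)(C)C)[C@@H]12 | intermediate
20 | (3S,3aR,4Z,7aS)-4-[(2E,4E)-1-hydroxyhexa-2,4-dien-1-ylidene]-7-methoxy-3,6,7a-trimethyl-2,5-dioxo-2,3,3a,4,5,7a-hexahydro-1-benzofuran-3-aminium trifluoroacetate | C/C=C/C=C/C(O)=C1/C(=O)C(C)=C(OC)[C@@]2(C)OC(=O)[C@@](C)([NH3+])[C@@H]12.[O-]C(=O)C(F)(F)F | intermediate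
21 | (2E)-4-tert-butoxy-4-oxobut-2-enoic acid (mono-tert-butyl fumarate) | CC(C)(C)OC(=O)/C=C/C(=O)O | starting material
22 | tert-butyl (2E)-4-chloro-4-oxobut-2-enoate | CC(C)(C)OC(=O)/C=C/C(Cl)=O | intermediate
23 | tert-butyl (2E)-4-{[(3S,3aR,4Z,7aS)-4-[(2E,4E)-1-hydroxyhexa-2,4-dien-1-ylidene]-7-methoxy-3,6,7a-trimethyl-2,5-dioxo-2,3,3a,4,5,7a-hexahydro-1-benzofuran-3-yl]amino}-4-oxobut-2-enoate | C/C=C/C=C/C(O)=C1/C(=O)C(C)=C(OC)[C@@]2(C)OC(=O)[C@@](C)(NC(=O)/C=C/C(=O)OC(C)(C)C)[C@@H]12 | intermediate
24 | (2E)-4-{[(3S,3aR,4Z,7aS)-4-[(2E,4E)-1-hydroxyhexa-2,4-dien-1-ylidene]-7-methoxy-3,6,7a-trimethyl-2,5-dioxo-2,3,3a,4,5,7a-hexahydro-1-benzofuran-3-yl]amino}-4-oxobut-2-enoic acid | C/C=C/C=C/C(O)=C1/C(=O)C(C)=C(OC)[C@@]2(C)OC(=O)[C@@](C)(NC(=O)/C=C/C(=O)O)[C@@H]12 | intermediate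
25 | sorbicillactone A, (2E)-4-{[(3S,3aR,4Z,7aS)-7-hydroxy-4-[(2E,4E)-1-hydroxyhexa-2,4-dien-1-ylidene]-3,6,7a-trimethyl-2,5-dioxo-2,3,3a,4,5,7a-hexahydro-1-benzofuran-3-yl]amino}-4-oxobut-2-enoic acid | C/C=C/C=C/C(O)=C1/C(=O)C(C)=C(O)[C@@]2(C)OC(=O)[C@@](C)(NC(=O)/C=C/C(=O)O)[C@@H]12 | target

## Step count and risks

Total step count: 10. Longest linear sequence: 8 steps (1, 2, 3, 6, 7, 8, 9, 10 from (S)-2-methylserine); the squarate branch (steps 4, 5) joins at step 6.

Steps most likely to fail:

Step 6 (Proposed new method). The 6π closure of the dioxido-triene, whose C7a terminus carries an inward methyl group, may be slow, so that the open bis-enolate is merely protonated on work-up. The facial selectivity at C3a, which rests on a steric model of the quaternary centre, may be low. Some cis addition would lose material to an acyclic diketone. The fallback separates the events and runs them in the neutral manifold with known reaction types; it sets out from 10 and 5. 11 and 12 would be generated and combined at −78 °C as before, and both magnesium alkoxides silylated cold (Me3SiOSO2CF3, 2,6-lutidine) to give the isolable trans-bis(trimethylsilyl) ether of the cyclobutenediol F1. Heating F1 in toluene (80–110 °C) should effect the thermal 4π opening/6π closure known for 3-alkenylcyclobutenes and give the bis-silylated cyclohexadiene (silyl enol ether at C5, silyl ether at C7a) F2. If the facial selectivity is low, the C3a/C7a diastereomers can be separated by chromatography at this stage. Bu4NF/AcOH in THF would then cleave both silyl groups, the freed C7a alcohol lactonising onto the methyl ester, and the fallback comes back to the route at 16.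

Step 7. O-Acylation of the enolate or N-acylation of the carbamate anion may compete with C-acylation, and excess amide base may erode the product. The fallback sets out from 16 and replaces acylation by aldol addition and oxidation. The dianion 18 (2.1 equiv LiN(SiMe3)2, THF, −78 °C) would add to (2E,4E)-hexa-2,4-dienal to give the C4 β-hydroxy ketone F3 as a mixture of epimers at C4 and at the carbinol carbon. Dess–Martin oxidation of F3 removes both new stereocentres and comes back to the route at 19.

Step 10. Water addition at C7, which is flanked by the quaternary C7a, may be slow, so that hydrolysis of the enol ether stalls or the longer acid exposure degrades the polyenone. The fallback sets out from 23 and cleaves the O–CH3 bond instead of the C7–O bond: SN2 demethylation with LiCl in DMF (60–80 °C) would give the tert-butyl ester with free C7 enol F4. CF3CO2H in CH2Cl2 then removes the tert-butyl ester and the fallback comes back to the route at 25.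

## Further compounds

F1 | step 6 | methyl (2S,3E)-2-[(tert-butoxycarbonyl)amino]-4-[3-methoxy-2,4-dimethyl-1,4-bis(trimethylsilyloxy)cyclobut-2-en-1-yl]-2-methylbut-3-enoate, silyloxy groups trans, ring stereocentres left open | COC1=C(C)C(O[Si](C)(C)C)(/C=C/[C@](C)(NC(=O)OC(C)(C)C)C(=O)OC)C1(C)O[Si](C)(C)C
F2 | step 6 | methyl (2S)-2-[(tert-butoxycarbonyl)amino]-2-[5-methoxy-4,6-dimethyl-3,6-bis(trimethylsilyloxy)cyclohexa-2,4-dien-1-yl]propanoate, ring C1 and C6 configured as C3a and C7a of 16 | C1=C(O[Si](C)(C)C)C(C)=C(OC)[C@@](C)(O[Si](C)(C)C)[C@H]1[C@](C)(NC(=O)OC(C)(C)C)C(=O)OC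
F3 | step 7 | tert-butyl N-[(3S,3aR,7aS)-4-[(2E,4E)-1-hydroxyhexa-2,4-dien-1-yl]-7-methoxy-3,6,7a-trimethyl-2,5-dioxo-2,3,3a,4,5,7a-hexahydro-1-benzofuran-3-yl]carbamate, mixture of epimers at C4 and at the carbinol carbon | C/C=C/C=C/C(O)C1C(=O)C(C)=C(OC)[C@@]2(C)OC(=O)[C@@](C)(NC(=O)OC(C)(C)C)[C@@H]12
F4 | step 10 | tert-butyl (2E)-4-{[(3S,3aR,4Z,7aS)-7-hydroxy-4-[(2E,4E)-1-hydroxyhexa-2,4-dien-1-ylidene]-3,6,7a-trimethyl-2,5-dioxo-2,3,3a,4,5,7a-hexahydro-1-benzofuran-3-yl]amino}-4-oxobut-2-enoate | C/C=C/C=C/C(O)=C1/C(=O)C(C)=C(O)[C@@]2(C)OC(=O)[C@@](C)(NC(=O)/C=C/C(=O)OC(C)(C)C)[C@@H]12
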